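**Retrosynthetic overview**
1. Target 17 ⇐ diol 15 by C–O acylation of the secondary C8–OH; 15 ⇐ ketone 11 by addition of a crotonoyl anion equivalent to C7.
2. 11 ⇐ 10 by one hydrogenation that sets C6 and C3.
3. 10 ⇐ dienone acid 8 by the key C–O step: a one-flask lactonization/α-hydroxylation that closes the γ-lactone (O1–C8a) and installs C8–OH trans to it.
4. 8 ⇐ cycloheptadienone 5 by allylic oxidation of the isopropenyl group; 5 ⇐ (R)-carvone 1 by one-carbon ring expansion.
5. Ring order: seven-membered carbocycle first, γ-lactone second; C8, C6, C3 and C7 are then all set by attack on the convex face (the face of H-3a and H-8a) of the cis-fused bicycle.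

Assumption: bicyclic compounds are numbered as cyclohepta[b]furans (O1, C2, C3, C3a, C4–C8, C8a); for 3 and 4, whose extra stereocentres are destroyed in step 3, only the expected major epimer is drawn. Selectivities are predictions, not measured results.

**Step 1**
Reactants: 1 (R)-(−)-carvone
Product: 2 trimethyl{[(3R)-6-methyl-3-(prop-1-en-2-yl)cyclohexa-1,5-dien-1-yl]oxy}silane
Conditions: LiN(iPr)2, THF, −78 °C; Me3SiCl, −78 → 0 °C
Reagents that add atoms: chlorotrimethylsilane, C[Si](C)(C)Cl
Why: Kinetic α′-deprotonation of the enone and O-silylation (kinetic silyl enol ether formation) give the cross-conjugated 2-silyloxydiene without touching the stereocentre.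

**Step 2**
Reactants: 2 silyl dienol ether
Product: 3 trimethyl{[(1R,5R,6S)-2-methyl-5-(prop-1-en-2-yl)bicyclo[4.1.0]hept-2-en-1-yl]oxy}silane
Conditions: Et2Zn, CH2I2, toluene, 0 °C → rt
Reagents that add atoms: diiodomethane, ICI
Why: Simmons–Smith (Furukawa) cyclopropanation is selective for the most electron-rich alkene, the silyl enol ether; the new centres (CH2 anti to isopropenyl) are erased in step 3.

**Step 3**
Reactants: 3 siloxycyclopropane
Product: 5 (5R)-2-methyl-5-(prop-1-en-2-yl)cyclohepta-2,6-dien-1-one, via chloro ketone 4 (not isolated)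
Conditions: FeCl3, DMF, 0 °C; then NaOAc, MeOH, reflux
Reagents that add atoms: none
Why: Ito–Saegusa ring expansion: one-electron oxidation by trivalent iron gives an alkoxy radical that cleaves the internal cyclopropane bond, chlorine transfer gives β-chloro ketone 4, and acetate-mediated loss of HCl gives the cross-conjugated dienone.

**Step 4**
Reactants: 5 cycloheptadienone
Product: 6 (5R)-5-(3-hydroxyprop-1-en-2-yl)-2-methylcyclohepta-2,6-dien-1-one
Conditions: SeO2 (30 mol%), t-BuOOH, CH2Cl2, 0 °C → rt
Reagents that add atoms: tert-butyl hydroperoxide, CC(C)(C)OO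
Why: Selenium dioxide allylic oxidation (ene reaction, then 2,3-sigmatropic shift) attacks the only electron-rich alkene and, by the usual CH3 > CH preference of a 1,1-disubstituted alkene, its methyl group; the enone alkenes are deactivated.

**Step 5**
Reactants: 6 allylic alcohol
Product: 8 2-[(1R)-5-methyl-4-oxocyclohepta-2,5-dien-1-yl]prop-2-enoic acid, via enal 7 (not isolated)
Conditions: TEMPO (10 mol%), PhI(OAc)2, CH2Cl2, rt; then NaClO2, NaH2PO4, 2-methyl-2-butene, t-BuOH/H2O, 0 °C
Reagents that add atoms: sodium chlorite, [Na+].[O-]Cl=O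
Why: Oxoammonium oxidation of the primary allylic alcohol to enal 7 followed by Pinnick oxidation; both tolerate the dienone and leave the stereocentre alone.

**Step 6 (key C–O step)**
Reactants: 8 dienone acid
Product: 10 (3aS,8S,8aR)-8-hydroxy-6-methyl-3-methylidene-3a,4,8,8a-tetrahydro-2H-cyclohepta[b]furan-2,7(3H)-dione, via keto lactone 9 (not isolated)
Conditions: 9-amino-9-deoxy-epi-quinine (20 mol%), CF3CO2H (40 mol%), 3-phenyl-2-(phenylsulfonyl)oxaziridine (1.2 equiv, slow addition), wet 1,4-dioxane, 25 °C
Reagents that add atoms: 3-phenyl-2-(phenylsulfonyl)oxaziridine, O=S(=O)(c1ccccc1)N1OC1c1ccccc1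
Why: Proposed new method: an amine-catalysed iminium/enamine relay; the primary amine condenses with the dienone, the tethered carboxylate adds 5-exo to the enone β-carbon next to the stereocentre on the face of its own tether (so the γ-lactone is cis-fused, keto lactone 9 held as its enamine), and this regiodefined cross-conjugated enamine takes oxygen from the N-sulfonyloxaziridine on the convex face, anti to the new C–O bond, before it can tautomerise, giving the trans hydroxy lactone (8S, 8aR) after hydrolysis. The closest known reactions are primary-amine-catalysed epoxidation of cyclic enones with H2O2 and amine-catalysed α-oxidation of ketones with electrophilic oxygen donors; a carboxylate as conjugate nucleophile paired with external electrophilic hydroxylation (a formal anti-hydroxylactonization of an enone) has not been described.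

**Step 7**
Reactants: 10 hydroxy lactone enone
Product: 11 (3R,3aS,6S,8S,8aR)-8-hydroxy-3,6-dimethylhexahydro-2H-cyclohepta[b]furan-2,7(3H)-dione
Conditions: [Ir(cod)(PCy3)(py)]PF6 (5 mol%), H2 (1 atm), CH2Cl2, rt
Reagents that add atoms: none
Why: Hydroxyl-directed homogeneous hydrogenation: the C8–OH on the convex face delivers H2 to that face of the C5=C6 enone alkene (sets 6S), and the exocyclic methylene is reduced from the same exposed face of the cis-fused lactone (sets 3R).

**Step 8**
Reactants: 11 hydroxy keto lactone; 12 (E)-crotonaldehyde diethyl acetal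
Product: 15 (3R,3aS,6S,7S,8S,8aR)-7-[(2E)-but-2-enoyl]-7,8-dihydroxy-3,6-dimethyloctahydro-2H-cyclohepta[b]furan-2-one, via organocerium reagent 13 (not isolated), via dienyl carbinol 14 (not isolated)
Conditions: 12 (3 equiv), n-BuLi/t-BuOK, THF, −95 °C; CeCl3, −78 °C; then 11, −78 °C; then 0.5 M HCl, THF, 0 °C
Reagents that add atoms: (E)-crotonaldehyde diethyl acetal, C/C=C/C(OCC)OCC; water, O
Why: 1,2-Addition of an α-metalated alkoxydiene (a crotonoyl anion equivalent from 1,4-elimination/α-metalation of the acetal) as its organocerium; with the C8 alkoxide chelated in the carbonyl plane the reagent attacks C7 from the convex face anti to the C6 methyl (sets 7S), and acid hydrolysis of the dienol ether, with protonation at the diene terminus, gives the (E)-enone.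

**Step 9**
Reactants: 15 diol; 16 isobutyric anhydride
Product: 17 (3R,3aS,6S,7S,8S,8aR)-7-[(2E)-but-2-enoyl]-7-hydroxy-3,6-dimethyl-2-oxooctahydro-2H-cyclohepta[b]furan-8-yl 2-methylpropanoate
Conditions: (i-PrCO)2O, DMAP (cat.), pyridine, CH2Cl2, 0 °C
Reagents that add atoms: isobutyric anhydride, CC(C)C(=O)OC(=O)C(C)C
Why: DMAP-catalysed acyl transfer esterifies the secondary C8–OH selectively over the tertiary α-keto C7–OH; no stereocentre is affected.

**Compound list**
1 | (R)-(−)-carvone | O=C1C(C)=CC[C@@H](C(C)=C)C1 | starting material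
2 | trimethyl{[(3R)-6-methyl-3-(prop-1-en-2-yl)cyclohexa-1,5-dien-1-yl]oxy}silane | CC1=CC[C@@H](C(C)=C)C=C1O[Si](C)(C)C | intermediate
3 | trimethyl{[(1R,5R,6S)-2-methyl-5-(prop-1-en-2-yl)bicyclo[4.1.0]hept-2-en-1-yl]oxy}silane | CC1=CC[C@@H](C(C)=C)[C@@H]2C[C@]12O[Si](C)(C)C | intermediate
4 | (5S,6R)-6-chloro-2-methyl-5-(prop-1-en-2-yl)cyclohept-2-en-1-one (formed in situ) | CC1=CC[C@@H](C(C)=C)[C@H](Cl)CC1=O | intermediate
5 | (5R)-2-methyl-5-(prop-1-en-2-yl)cyclohepta-2,6-dien-1-one | CC1=CC[C@@H](C(C)=C)C=CC1=O | intermediate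
6 | (5R)-5-(3-hydroxyprop-1-en-2-yl)-2-methylcyclohepta-2,6-dien-1-one | CC1=CC[C@@H](C(=C)CO)C=CC1=O | intermediate
7 | 2-[(1R)-5-methyl-4-oxocyclohepta-2,5-dien-1-yl]prop-2-enal (formed in situ) | CC1=CC[C@@H](C(=C)C=O)C=CC1=O | intermediate
8 | 2-[(1R)-5-methyl-4-oxocyclohepta-2,5-dien-1-yl]prop-2-enoic acid | CC1=CC[C@@H](C(=C)C(=O)O)C=CC1=O | intermediate
9 | (3aS,8aS)-6-methyl-3-methylidene-3a,4,8,8a-tetrahydro-2H-cyclohepta[b]furan-2,7(3H)-dione, cis-fused keto lactone (formed in situ) | O=C1C(C)=CC[C@@H]2[C@@H](OC(=O)C2=C)C1 | intermediate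
10 | (3aS,8S,8aR)-8-hydroxy-6-methyl-3-methylidene-3a,4,8,8a-tetrahydro-2H-cyclohepta[b]furan-2,7(3H)-dione | O=C1C(C)=CC[C@@H]2[C@@H](OC(=O)C2=C)[C@@H]1O | intermediate
11 | (3R,3aS,6S,8S,8aR)-8-hydroxy-3,6-dimethylhexahydro-2H-cyclohepta[b]furan-2,7(3H)-dione | O=C1[C@@H](C)CC[C@@H]2[C@@H](OC(=O)[C@@H]2C)[C@@H]1O | intermediate
12 | (2E)-1,1-diethoxybut-2-ene (crotonaldehyde diethyl acetal) | C/C=C/C(OCC)OCC | starting material
13 | [(1Z)-1-ethoxybuta-1,3-dien-1-yl]cerium dichloride (formed in situ) | CCO/C(=C/C=C)[Ce](Cl)Cl | intermediate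
14 | (3R,3aS,6S,7S,8S,8aR)-7-[(1E)-1-ethoxybuta-1,3-dien-1-yl]-7,8-dihydroxy-3,6-dimethyloctahydro-2H-cyclohepta[b]furan-2-one (formed in situ) | C=C/C=C(/OCC)[C@]1(O)[C@@H](C)CC[C@@H]2[C@@H](OC(=O)[C@@H]2C)[C@@H]1O | intermediate
15 | (3R,3aS,6S,7S,8S,8aR)-7-[(2E)-but-2-enoyl]-7,8-dihydroxy-3,6-dimethyloctahydro-2H-cyclohepta[b]furan-2-one | C/C=C/C(=O)[C@]1(O)[C@@H](C)CC[C@@H]2[C@@H](OC(=O)[C@@H]2C)[C@@H]1O | intermediate
16 | isobutyric anhydride | CC(C)C(=O)OC(=O)C(C)C | starting material
17 | (3R,3aS,6S,7S,8S,8aR)-7-[(2E)-but-2-enoyl]-7-hydroxy-3,6-dimethyl-2-oxooctahydro-2H-cyclohepta[b]furan-8-yl 2-methylpropanoate | C/C=C/C(=O)[C@]1(O)[C@@H](C)CC[C@@H]2[C@@H](OC(=O)[C@@H]2C)[C@@H]1OC(=O)C(C)C | target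

**Step count and risks**
Total steps: 9. Longest linear sequence: 9 (from 1).

The three steps most likely to fail:

Step 6, the proposed relay. Iminium formation on the α-methyl cross-conjugated dienone may be slow, and γ-deprotonation of the iminium could isomerise the ring towards a tropone. The amine can also be captured by the α-methylene lactone or oxidised by the oxaziridine. The fallback uses known chemistry, sets out from 8 and comes back at 10. Catalytic camphorsulfonic acid in CH2Cl2 closes the lactone by intramolecular oxa-Michael addition to give keto lactone 9, now isolated. TMSOTf/Et3N at −78 °C converts 9 into the cross-conjugated silyl dienol ether F1. Rubottom oxidation of F1 with dimethyldioxirane (acetone, −40 °C) from the convex face, followed by mild acidic work-up, gives 10.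

Step 8. The alkoxide-rich reagent may open the lactone, epimerise C6 or C3, or trigger β-elimination of the lactone oxygen. Facial selectivity next to the C8 oxygen is also not secured; the usual preference of cyclic α-hydroxy ketones would give the wrong C7 epimer, and the prediction rests on chelation plus the convex-face and methyl bias. The fallback sets out from 11 and comes back at 15. 1-Lithio-1-methoxyallene (methoxyallene, n-BuLi, THF, −78 °C, then CeCl3) adds to the ketone to give the methoxyallenyl carbinol F2. Dilute aqueous acid hydrolyses F2 to the α′-hydroxy vinyl ketone F3. Cross-metathesis of F3 with (Z)-but-2-ene, using the second-generation Grubbs catalyst RuCl2(=CHPh)(PCy3)(H2IMes), installs the (E)-propenyl terminus and gives 15. This fallback addresses reagent basicity, not the facial question.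

Step 4. The ene reaction may instead abstract the doubly allylic ring C5–H, giving a tertiary alcohol or aromatising to a tropone, or the product may over-oxidise. The fallback sets out from 5 and comes back at 7. Ene-type chlorination with Ca(OCl)2 and CO2 (CH2Cl2/H2O, 0 °C) gives the allylic chloride F4. Oxidation of F4 with N-methylmorpholine N-oxide (MeCN, rt) gives enal 7, now isolated, which re-enters at the NaClO2 stage of step 5.

**Further compounds**
F1 | step 6 | (3aS,8aR)-6-methyl-3-methylidene-7-(trimethylsilyloxy)-3,3a,4,8a-tetrahydro-2H-cyclohepta[b]furan-2-one | CC1=CC[C@@H]2[C@@H](OC(=O)C2=C)C=C1O[Si](C)(C)C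
F2 | step 8 | (3R,3aS,6S,7S,8S,8aR)-7,8-dihydroxy-7-(1-methoxypropa-1,2-dien-1-yl)-3,6-dimethyloctahydro-2H-cyclohepta[b]furan-2-one | C=C=C(OC)[C@]1(O)[C@@H](C)CC[C@@H]2[C@@H](OC(=O)[C@@H]2C)[C@@H]1O
F3 | step 8 | (3R,3aS,6S,7S,8S,8aR)-7,8-dihydroxy-3,6-dimethyl-7-(prop-2-enoyl)octahydro-2H-cyclohepta[b]furan-2-one | C=CC(=O)[C@]1(O)[C@@H](C)CC[C@@H]2[C@@H](OC(=O)[C@@H]2C)[C@@H]1O
F4 | step 4 | (5R)-5-(3-chloroprop-1-en-2-yl)-2-methylcyclohepta-2,6-dien-1-one | CC1=CC[C@@H](C(=C)CCl)C=CC1=O
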